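**Retrosynthetic overview**
1. The γ-lactone (hydroxyphthalide) on ring B is cut at the aryl–C(acetal) bond. Forward, a benzyloxymethyl (BOM) ester C–H is arylated by the ortho C–Br under chiral palladium catalysis, so the acetal carbon reacts as a formyl-anion equivalent and arrives as the (S)-O-benzyl acetal.
2. End game: NaBH4 turns two ArCHO groups into the two CH2OH groups, then neutral hydrogenolysis frees the phenols and the lactol without breaking the acetal C–O bond.
3. Depsidone ring: the ether bond comes from an intramolecular Ullmann closure of an iodo-bromo depside, the ester bond from mixed-anhydride coupling of a ring A salicylic acid with a ring B phenol.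
4. Ring A acid from methyl orsellinate (formylation, O-benzylation, ester cleavage); ring B phenol from 2-bromo-4,6-dimethoxybenzoic acid (demethylation, esterification, formylation, iodination).
5. Ring order: both benzene rings are bought; the seven-membered ring is closed third (ester, then ether); the γ-lactone is closed last.

Assumption: the lactol carbon is (S) as drawn; a free 3-hydroxyphthalide can epimerise by ring–chain tautomerism in protic acid or base, so the centre is carried as its O-benzyl acetal, released only in the last step under neutral conditions, and the product kept as a solid; methyl orsellinate and 2-bromo-4,6-dimethoxybenzoic acid are taken as catalogue compounds.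

**Step 1**
Reactants: 1 methyl orsellinate (methyl 2,4-dihydroxy-6-methylbenzoate)
Product: 3 methyl 3-formyl-2,4-dihydroxy-6-methylbenzoate (methyl haematommate), via chloro(methoxy)methyl adduct 2 (not isolated)
Conditions: Cl2CHOMe, TiCl4, CH2Cl2, −10 → 0 °C; then 1 M HCl
Reagents that add atoms: dichloromethyl methyl ether COC(Cl)Cl; water O
Why: Rieche formylation, in which the titanium phenoxide chelate directs the electrophile to C-3 between the two hydroxyls and aqueous work-up hydrolyses the α-chloro ether to the aldehyde.

**Step 2**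
Reactants: 3 methyl haematommate
Product: 4 methyl 4-(benzyloxy)-3-formyl-2-hydroxy-6-methylbenzoate
Conditions: BnBr, K2CO3, acetone, reflux
Reagents that add atoms: benzyl bromide BrCc1ccccc1
Why: Williamson ether synthesis; the 2-OH is locked between the ester and aldehyde carbonyls, so the more acidic, less hindered 4-OH is alkylated.

**Step 3**
Reactants: 4 methyl 4-(benzyloxy)-3-formyl-2-hydroxy-6-methylbenzoate
Product: 5 4-(benzyloxy)-3-formyl-2-hydroxy-6-methylbenzoic acid
Conditions: LiI, EtOAc, reflux; then 1 M HCl
Reagents that add atoms: none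
Why: SN2 dealkylation of the methyl ester by iodide at the methyl carbon, which does not depend on access to the di-ortho-substituted carbonyl and leaves the aldehyde and benzyl ether alone.

**Step 4**
Reactants: 6 2-bromo-4,6-dimethoxybenzoic acid
Product: 7 2-bromo-4,6-dihydroxybenzoic acid
Conditions: BBr3, CH2Cl2, −78 °C → rt; then H2O
Reagents that add atoms: none
Why: Lewis-acid cleavage of both aryl methyl ethers (BBr3 demethylation); the aryl bromide is inert.

**Step 5**
Reactants: 7 2-bromo-4,6-dihydroxybenzoic acid
Product: 8 methyl 2-bromo-4,6-dihydroxybenzoate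
Conditions: MeI (1.05 equiv), KHCO3, DMF, rt
Reagents that add atoms: iodomethane CI
Why: SN2 O-alkylation of the carboxylate; bicarbonate ionises only the acid, so the phenols stay free.

**Step 6**
Reactants: 8 methyl 2-bromo-4,6-dihydroxybenzoate
Product: 10 methyl 6-bromo-3-formyl-2,4-dihydroxybenzoate, via chloro(methoxy)methyl adduct 9 (not isolated)
Conditions: Cl2CHOMe, TiCl4, CH2Cl2, −10 → 0 °C; then 1 M HCl
Reagents that add atoms: dichloromethyl methyl ether COC(Cl)Cl; water O
Why: Rieche formylation, directed by titanium chelation to C-3 between the hydroxyls (C-5 is flanked by bromine); any 5-formyl isomer is removed by crystallisation.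

**Step 7**
Reactants: 10 methyl 6-bromo-3-formyl-2,4-dihydroxybenzoate
Product: 11 methyl 6-bromo-3-formyl-2,4-dihydroxy-5-iodobenzoate
Conditions: NIS, CF3CO2H (cat.), MeCN, rt
Reagents that add atoms: N-iodosuccinimide O=C1CCC(=O)N1I
Why: electrophilic aromatic iodination at the only free ring position, which is ortho and para to the two hydroxyls.

**Step 8**
Reactants: 5 4-(benzyloxy)-3-formyl-2-hydroxy-6-methylbenzoic acid; 11 methyl 6-bromo-3-formyl-2,4-dihydroxy-5-iodobenzoate
Product: 12 methyl 4-{[4-(benzyloxy)-3-formyl-2-hydroxy-6-methylbenzoyl]oxy}-6-bromo-3-formyl-2-hydroxy-5-iodobenzoate (depside)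
Conditions: (CF3CO)2O, toluene, rt; then aq. NaHCO3
Reagents that add atoms: none
Why: mixed-anhydride esterification (the trifluoroacetic anhydride depside method); the 4-OH of 11 is the only phenol not held between two carbonyl groups, and transient aryl trifluoroacetates are cleaved on work-up.

**Step 9**
Reactants: 12 depside
Product: 13 methyl 3-(benzyloxy)-6-bromo-4,9-diformyl-8-hydroxy-1-methyl-11-oxo-11H-dibenzo[b,e][1,4]dioxepine-7-carboxylate (depsidone)
Conditions: CuI (20 mol %), N,N-dimethylglycine (40 mol %), Cs2CO3, 1,4-dioxane, 90 °C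
Reagents that add atoms: none
Why: intramolecular Ullmann diaryl ether synthesis; the ring A phenoxide reaches only the C–I carbon (seven-membered closure, iodide much faster than bromide), which leaves the neighbouring bromide for the key step.

**Step 10**
Reactants: 13 depsidone methyl ester
Product: 15 (benzyloxy)methyl 3-(benzyloxy)-8-[(benzyloxy)methoxy]-6-bromo-4,9-diformyl-1-methyl-11-oxo-11H-dibenzo[b,e][1,4]dioxepine-7-carboxylate, via lithium carboxylate 14 (not isolated)
Conditions: LiI, EtOAc, reflux; evaporate; then BOMCl, i-Pr2NEt, DMF, 0 °C → rt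
Reagents that add atoms: benzyl chloromethyl ether ClCOCc1ccccc1
Why: SN2 demethylation by iodide, then O-alkylation of the carboxylate and the remaining phenol by the α-chloro ether, which installs the BOM ester (the future lactol carbon) and protects the phenol in one pot.

**Step 11 (key step)**
Reactants: 15 BOM ester aryl bromide
Product: 16 (S)-O-benzyl pseudo-ester: depsidone with 1-methyl, 3-benzyloxy, 4-formyl, 8-(benzyloxy)methoxy, 9-formyl, whose C-6 and C-7 are bridged by CH(OCH2Ph)–O–C(=O) (acetal carbon on C-6, S configuration; carbonyl on C-7)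
Conditions: Pd2(dba)3 (5 mol %), chiral bulky monophosphine L* (binepine type, 12 mol %; antipode picked on the model BOM 2-bromobenzoate to give S), CsOPiv (30 mol %), Cs2CO3 (1.5 equiv), mesitylene, 110 °C
Reagents that add atoms: none
Why: Proposed new method: zerovalent palladium inserts into the C–Br bond ortho to the ester, pivalate-assisted concerted metalation–deprotonation removes one of the two enantiotopic hydrogens of the O–CH2–O group (the most acidic sp3 C–H in reach, through a six-membered palladacycle), and reductive elimination forms the aryl–C bond and the γ-lactone; the acetal carbon, normally electrophilic, thus reacts as an alkylpalladium formyl-anion equivalent with the electrophilic aryl carbon, and the chiral phosphine, which distinguishes the two C–H bonds in the metalation step, sets the (S) acetal centre; the closest known chemistry is enantioselective palladium-catalysed intramolecular methylene C(sp3)–H arylation of aryl halides and C–H palladation next to oxygen, and the main uncertainty is that the ester must react through its less stable E rotamer.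

**Step 12**
Reactants: 16 (S)-O-benzyl pseudo-ester dialdehyde
Product: 17 the corresponding diol: as 16 but with CH2OH at C-4 and C-9, acetal carbon (S)
Conditions: NaBH4, CeCl3·7H2O, THF/MeOH, −40 °C; AcOH quench
Reagents that add atoms: none
Why: Luche-type chemoselective hydride reduction of the two aryl aldehydes at low temperature, which leaves the aryl ester and the pseudo-ester lactone intact and does not involve the stereocentre.

**Step 13**
Reactants: 17 diol
Product: 19 (S)-consalazinic acid (target), via aryl hemiformal 18 (not isolated)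
Conditions: H2 (1 atm), 10 % Pd/C, EtOAc/THF, rt; filter, evaporate below 30 °C
Reagents that add atoms: none
Why: catalytic hydrogenolysis cleaves the three O–CH2Ph bonds at the benzyl carbon, so the acetal C–O bond is never broken and (S) is retained, and the aryl hemiformal left from the BOM ether loses formaldehyde spontaneously.

**Compound list**
1 | methyl 2,4-dihydroxy-6-methylbenzoate (methyl orsellinate) | COC(=O)c1c(C)cc(O)cc1O | starting material
2 | methyl 3-[chloro(methoxy)methyl]-2,4-dihydroxy-6-methylbenzoate (racemic at the new carbon, titanium-bound in the flask) | COC(=O)c1c(C)cc(O)c(C(Cl)OC)c1O | intermediate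
3 | methyl 3-formyl-2,4-dihydroxy-6-methylbenzoate (methyl haematommate) | COC(=O)c1c(C)cc(O)c(C=O)c1O | intermediate
4 | methyl 4-(benzyloxy)-3-formyl-2-hydroxy-6-methylbenzoate | COC(=O)c1c(C)cc(OCc2ccccc2)c(C=O)c1O | intermediate
5 | 4-(benzyloxy)-3-formyl-2-hydroxy-6-methylbenzoic acid | OC(=O)c1c(C)cc(OCc2ccccc2)c(C=O)c1O | intermediate
6 | 2-bromo-4,6-dimethoxybenzoic acid | OC(=O)c1c(Br)cc(OC)cc1OC | starting material
7 | 2-bromo-4,6-dihydroxybenzoic acid | OC(=O)c1c(Br)cc(O)cc1O | intermediate
8 | methyl 2-bromo-4,6-dihydroxybenzoate | COC(=O)c1c(Br)cc(O)cc1O | intermediate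
9 | methyl 6-bromo-3-[chloro(methoxy)methyl]-2,4-dihydroxybenzoate (racemic at the new carbon) | COC(=O)c1c(Br)cc(O)c(C(Cl)OC)c1O | intermediate
10 | methyl 6-bromo-3-formyl-2,4-dihydroxybenzoate | COC(=O)c1c(Br)cc(O)c(C=O)c1O | intermediate
11 | methyl 6-bromo-3-formyl-2,4-dihydroxy-5-iodobenzoate | COC(=O)c1c(Br)c(I)c(O)c(C=O)c1O | intermediate
12 | methyl 4-{[4-(benzyloxy)-3-formyl-2-hydroxy-6-methylbenzoyl]oxy}-6-bromo-3-formyl-2-hydroxy-5-iodobenzoate (depside) | COC(=O)c1c(Br)c(I)c(OC(=O)c2c(C)cc(OCc3ccccc3)c(C=O)c2O)c(C=O)c1O | intermediate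
13 | methyl 3-(benzyloxy)-6-bromo-4,9-diformyl-8-hydroxy-1-methyl-11-oxo-11H-dibenzo[b,e][1,4]dioxepine-7-carboxylate | COC(=O)c1c(Br)c2Oc3c(C=O)c(OCc4ccccc4)cc(C)c3C(=O)Oc2c(C=O)c1O | intermediate
14 | lithium 3-(benzyloxy)-6-bromo-4,9-diformyl-8-hydroxy-1-methyl-11-oxo-11H-dibenzo[b,e][1,4]dioxepine-7-carboxylate | [Li+].[O-]C(=O)c1c(Br)c2Oc3c(C=O)c(OCc4ccccc4)cc(C)c3C(=O)Oc2c(C=O)c1O | intermediate
15 | (benzyloxy)methyl 3-(benzyloxy)-8-[(benzyloxy)methoxy]-6-bromo-4,9-diformyl-1-methyl-11-oxo-11H-dibenzo[b,e][1,4]dioxepine-7-carboxylate | O=C(OCOCc5ccccc5)c1c(Br)c2Oc3c(C=O)c(OCc4ccccc4)cc(C)c3C(=O)Oc2c(C=O)c1OCOCc6ccccc6 | intermediate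
16 | (S)-O-benzyl pseudo-ester: depsidone (1-Me, 3-OBn, 4-CHO, 8-OCH2OBn, 9-CHO) with C-6/C-7 bridged by CH(OBn)–O–C(=O), acetal carbon S | Cc1cc(OCc4ccccc4)c(C=O)c2c1C(=O)Oc1c(C=O)c(OCOCc5ccccc5)c3c(c1O2)[C@@H](OCc6ccccc6)OC3=O | intermediate
17 | as 16 with CH2OH at C-4 and C-9, acetal carbon S | Cc1cc(OCc4ccccc4)c(CO)c2c1C(=O)Oc1c(CO)c(OCOCc5ccccc5)c3c(c1O2)[C@@H](OCc6ccccc6)OC3=O | intermediate
18 | (S)-lactol with free 3-OH and the 8-oxygen still carrying CH2OH (aryl hemiformal) | Cc1cc(O)c(CO)c2c1C(=O)Oc1c(CO)c(OCO)c3c(c1O2)[C@@H](O)OC3=O | intermediate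
19 | (S)-consalazinic acid: depsidone with 1-Me, 3-OH, 4-CH2OH, 8-OH, 9-CH2OH and a C-6/C-7-fused γ-lactone whose lactol carbon CH(OH) is S | Cc1cc(O)c(CO)c2c1C(=O)Oc1c(CO)c(O)c3c(c1O2)[C@@H](O)OC3=O | target

**Totals**
Total steps: 13. Longest linear sequence: 10 steps (steps 4–7, then 8–13, from 6 to 19).

**Three steps most likely to fail**

Step 11 (C–H arylation). Risks are protodebromination, slow metalation because the ester must adopt its E rotamer, and low enantioselectivity. The fallback sets out from 15 and comes back at 16. The same aryl–carbon bond is made intermolecularly with tert-butyl isocyanide as the formyl-anion equivalent: Pd(OAc)2, JohnPhos, Et3SiH, Na2CO3, DMF, 65 °C gives the N-tert-butyl aldimine F1, which dilute aqueous AcOH hydrolyses to the 6-formyl BOM ester F2. A chiral phosphoric acid (TRIP type) with catalytic benzyl alcohol in toluene then converts F2 into 16 by dynamic kinetic lactonisation. The reversibly formed benzyl hemiacetal attacks the neighbouring BOM ester and expels benzyloxymethanol, which returns benzyl alcohol and formaldehyde; the catalyst selects the (S) acetal.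

Step 9 (Ullmann closure). Risks are Smiles rearrangement or cleavage of the depside ester under base, which would scramble the ether and ester positions, and copper attack at the bromide. The fallback sets out from 4 and 11 and comes back at 15. The ether is made first: intermolecular Ullmann coupling of phenol 4 with iodide 11 (Cu2O, K2CO3, pyridine, reflux) gives the diaryl ether diester F3, which fixes the ether position before any aryl ester exists. LiI in EtOAc removes both methyl esters to give the diacid F4. DCC then closes the only possible lactone (ring A acid onto the ring B 4-OH) to give the depsidone acid F5. BOMCl with i-Pr2NEt alkylates its carboxyl and phenol to give 15.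

Step 8 (depside coupling). The risk is low conversion, because a di-ortho-substituted acid must acylate a phenol flanked by CHO and iodine. The fallback sets out from 5 (with 11) and comes back at 12. Acid 5 is condensed with acetone ((CF3CO)2O, CF3CO2H) to the salicylate acetonide, the 7-(benzyloxy)-8-formyl-2,2,5-trimethyl-4H-1,3-benzodioxin-4-one F6. The cesium phenoxide of 11 (Cs2CO3, DMF, 60 °C) opens F6 by acyl transfer under basic rather than acidic activation, releasing acetone and giving 12 with the ring A 2-OH already free.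

**Further compounds**
F1 | step 11 | (benzyloxy)methyl 3-(benzyloxy)-8-[(benzyloxy)methoxy]-6-[(tert-butylimino)methyl]-4,9-diformyl-1-methyl-11-oxo-11H-dibenzo[b,e][1,4]dioxepine-7-carboxylate | O=C(OCOCc5ccccc5)c1c(C=NC(C)(C)C)c2Oc3c(C=O)c(OCc4ccccc4)cc(C)c3C(=O)Oc2c(C=O)c1OCOCc6ccccc6
F2 | step 11 | (benzyloxy)methyl 3-(benzyloxy)-8-[(benzyloxy)methoxy]-4,6,9-triformyl-1-methyl-11-oxo-11H-dibenzo[b,e][1,4]dioxepine-7-carboxylate | O=C(OCOCc5ccccc5)c1c(C=O)c2Oc3c(C=O)c(OCc4ccccc4)cc(C)c3C(=O)Oc2c(C=O)c1OCOCc6ccccc6
F3 | step 9 | methyl 4-(benzyloxy)-2-[2-bromo-5-formyl-4,6-dihydroxy-3-(methoxycarbonyl)phenoxy]-3-formyl-6-methylbenzoate | COC(=O)c1c(C)cc(OCc2ccccc2)c(C=O)c1Oc1c(Br)c(C(=O)OC)c(O)c(C=O)c1O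
F4 | step 9 | 4-(benzyloxy)-2-(2-bromo-3-carboxy-5-formyl-4,6-dihydroxyphenoxy)-3-formyl-6-methylbenzoic acid | OC(=O)c1c(C)cc(OCc2ccccc2)c(C=O)c1Oc1c(Br)c(C(=O)O)c(O)c(C=O)c1O
F5 | step 9 | 3-(benzyloxy)-6-bromo-4,9-diformyl-8-hydroxy-1-methyl-11-oxo-11H-dibenzo[b,e][1,4]dioxepine-7-carboxylic acid | OC(=O)c1c(Br)c2Oc3c(C=O)c(OCc4ccccc4)cc(C)c3C(=O)Oc2c(C=O)c1O
F6 | step 8 | 7-(benzyloxy)-8-formyl-2,2,5-trimethyl-4H-1,3-benzodioxin-4-one | CC1(C)OC(=O)c2c(C)cc(OCc3ccccc3)c(C=O)c2O1
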